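The runs are simulated with constants of no real substance, and the scatter is random.

The easy step comes first: count turnovers. In the ash run the last reading, at 50.0 s, shows 8.2% target on 2 M of substrate, with 36 mM of free catalyst charged. That gives a mean turnover frequency, target made per catalyst charged per unit time, of 0.0911 s⁻¹.

| setting | ash | south | north-west |
|---|---|---|---|
| substrate | 2 M | 0.50 M | 2.0 M |
| partner | 2.4 M | 1.60 M | 1.60 M |
| free catalyst | 36 mM | 10 mM | 36 mM |
| remark | run made earlier |  |  |
| time |  | 4.0 min | 4.0 min |

- ash (time / s: target / %, substrate / %): 10.0: 2.0, 98.6; 15.0: 2.2, 97.5; 25.0: 3.4, 95.3; 30.0: 4.1, 95.0; 40.0: 5.8, 92.9; 50.0: 8.2, 90.9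

(scatter of a reading: 0.5 percentage points)

- the winner by amount of target, in percent of the substrate charged; "neither" if no more than 2 percentage points parts them (south / north-west / neither)
- how much target is there at the end, in percent of the substrate charged: south
- how much target is there at the end, in percent of the substrate charged: north-west

- no earlier run changes the charge of free catalyst; that part of a forecast is a guess

A note for whoever takes the bench. North-west holds the [substrate] and catalyst of ash with less partner, and I assume that this leaves the frequency as it is. By 4.0 min that makes 21.9 turnovers, so I expect 39.4% target. At one partner per target, my assumption, this needs 0.787 M, less than the 1.60 M charged. Don't touch the catalyst charge or the clock, since in this reckoning target moves in step with both, and no earlier run changes the catalyst charge.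

South is harder, as no earlier run varies [substrate]. The ash frequency gives 43.7%, and a frequency proportional to [substrate] gives 10.9%. I commit to their geometric mean, 21.9%, which is less than my figure for north-west, so north-west is my winner.

The forecast is lower than mine on both flasks  and gives 13% for south and 25% for north-west: “North-west wins under most readings”.

The flask gives 20.1% for south and 37.0% for north-west.

    substrate + catalyst intermediate B → catalyst intermediate C (k = 0.240 M⁻¹ s⁻¹)
    partner + free catalyst → catalyst intermediate A (k = 5.40 M⁻¹ s⁻¹)
    catalyst intermediate B → spent catalyst (k = 0.00100 s⁻¹)
    catalyst intermediate C → catalyst intermediate D (k = 64.0 s⁻¹)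
    catalyst intermediate D → free catalyst + target (k = 0.580 s⁻¹)
    catalyst intermediate A ⇌ catalyst intermediate B (K = 1.50, k = 0.200 s⁻¹)

Moving the ash partner charge to north-west's leaves the target at the last ash reading at 8.09%, against 8.13%. North-west's result is 20.5 turnovers per catalyst charged, on average 0.0856 s⁻¹, against the 0.0911 s⁻¹ I read from the ash readings.

A neighbour flask is north-west with 0.40 M of partner. At the ash frequency the clock offers 21.9 turnovers, but at one partner per target the partner pays for 11.1, fewer, so I reckon 20.0% target in this neighbour. The computed flask holds 20.0% target with 0% of its partner left: partner is the limiting reagent there.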